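Everything rests on forming the C4–C5 bond last, on a finished ring B. The feature exploited lies in ring A. Oxygen-bearing C3, fully substituted C4 (carrying C18 and C19) and C5 follow one another, and C5 adjoins oxygenated C6 of ring B. C5 can therefore serve as the carbon nucleophile of a C5=C6 enol ether toward C4 of a C3–C4 epoxide. One operation closes ring A, fixes C4 by inversion, delivers the 3α-oxygen and unveils the C6 ketone. The precursor is a Birch-derived 1-methoxycyclohexa-1,4-diene. Its C10 bears the methyl group and a two-carbon arm ending in an (E)-derived (3R,4R)-epoxide. Closure is necessarily cis, and C5 is then equilibrated to the trans fusion.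

Key step: step 15

Assumption: labdane numbering is used throughout (β = face of C20), and the Birch alkylation with the (S)-auxiliary is taken to set C10 as (S), the incoming methyl becoming C20.

Step 1
Reactants: 1 2,3-dimethylbenzoic acid; 2 (S)-2-(methoxymethyl)pyrrolidine
Product: 4 (S)-auxiliary amide of 2,3-dimethylbenzoic acid, via 2,3-dimethylbenzoyl chloride 3 (not isolated)
Conditions: SOCl2, cat. DMF, toluene, 70 °C; concentrate; 2, Et3N, CH2Cl2, 0 °C to rt
Reagents that add atoms: (S)-2-(methoxymethyl)pyrrolidine, COC[C@@H]1CCCN1 (compound 2); thionyl chloride, O=S(Cl)Cl (chlorine of 3 only)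
Why: Acid chloride formation followed by N-acylation of the secondary amine (Schotten–Baumann-type amidation) is routine and attaches the auxiliary that later controls C10.

Step 2
Reactants: 4 (S)-auxiliary amide of 2,3-dimethylbenzoic acid
Product: 6 5-hydroxy-2,3-dimethylbenzamide of the auxiliary, via aryl pinacol boronate 5 (not isolated)
Conditions: [Ir(OMe)(cod)]2 (cat.), 4,4'-di-tert-butyl-2,2'-bipyridine (cat.), B2pin2, THF, 80 °C; then 30% H2O2, aq NaOH, 0 °C
Reagents that add atoms: hydrogen peroxide, OO; bis(pinacolato)diboron, CC1(C)OB(OC1(C)C)B1OC(C)(C)C(C)(C)O1 (boron of 5 only)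
Why: Iridium-catalysed aromatic C–H borylation is governed by sterics and in this 1,2,3-trisubstituted ring can only reach C5, the one C–H flanked by two hydrogens, and the boronate is oxidised in the same flask at the same position (borylation–oxidation).

Step 3
Reactants: 6 5-hydroxy-2,3-dimethylbenzamide of the auxiliary; 7 iodomethane
Product: 8 5-methoxy-2,3-dimethylbenzamide of the auxiliary
Conditions: MeI, K2CO3, acetone, reflux
Reagents that add atoms: iodomethane, CI (compound 7)
Why: Williamson etherification of the phenoxide gives the aryl methyl ether that will become the C6 enol ether.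

Step 4
Reactants: 8 5-methoxy-2,3-dimethylbenzamide of the auxiliary; 9 allyl bromide
Product: 11 2-(but-3-enyl)-5-methoxy-3-methylbenzamide of the auxiliary, via benzylic lithium species 10 (not isolated)
Conditions: LDA, THF, −78 °C; allyl bromide, −78 °C to rt
Reagents that add atoms: allyl bromide, C=CCBr (compound 9)
Why: Lateral lithiation: LDA removes a proton from the ortho methyl group, whose anion is stabilised by the neighbouring amide, and SN2 allylation installs C12, C13 and C16 as a but-3-enyl chain, a mask for the C13 methyl ketone that, unlike a ketal, is inert to the Lewis acid of step 15.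

Step 5
Reactants: 11 2-(but-3-enyl)-5-methoxy-3-methylbenzamide of the auxiliary; 7 iodomethane
Product: 13 (1S)-2-(but-3-enyl)-5-methoxy-1,3-dimethylcyclohexa-2,5-diene-1-carboxamide of the auxiliary, via potassium amide enolate 12 (not isolated)
Conditions: K, NH3(l)–THF, t-BuOH (1 equiv), −78 °C; MeI, −78 °C, then evaporation of NH3
Reagents that add atoms: iodomethane, CI (compound 7)
Why: Auxiliary-controlled asymmetric Birch reduction–alkylation: the amide directs 1,4-reduction so that all three donor substituents stay on sp2 carbons and C7 is protonated, and the enolate is methylated under the control of the (S)-auxiliary, which sets C10 as (S) with C20 on the β face and leaves the carbonyl carbon as C1 of the future arm.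

Step 6
Reactants: 13 Birch product amide
Product: 14 [(1S)-2-(but-3-enyl)-5-methoxy-1,3-dimethylcyclohexa-2,5-dien-1-yl]methanol
Conditions: LiH2NBH3 (from BH3·NH3 and LDA, THF, 0 °C), THF, 0 °C to rt; aq NaOH work-up
Reagents that add atoms: none
Why: Lithium amidotrihydroborate is a small, strongly nucleophilic hydride that reduces hindered tertiary amides to primary alcohols with C–N cleavage, and the basic medium spares the enol ether and both isolated alkenes.

Step 7
Reactants: 14 neopentyl alcohol
Product: 15 (1S)-2-(but-3-enyl)-5-methoxy-1,3-dimethylcyclohexa-2,5-diene-1-carbaldehyde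
Conditions: n-Pr4N[RuO4] (cat.), N-methylmorpholine N-oxide, 4 Å MS, CH2Cl2, rt
Reagents that add atoms: none
Why: Ley–Griffith oxidation is neutral and stops at the aldehyde, which has no α-hydrogen, and no leaving group is ever placed on this neopentyl, doubly homoallylic carbon, so ring expansion is excluded.

Step 8
Reactants: 15 C1 aldehyde; 16 trimethyl phosphonoacetate
Product: 17 methyl (E)-3-[(1S)-dienyl]prop-2-enoate (C1=C2, C3 as ester)
Conditions: 16, NaH, THF, 0 °C; then 15, 0 to 40 °C
Reagents that add atoms: trimethyl phosphonoacetate, COC(=O)CP(=O)(OC)OC (compound 16)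
Why: Horner–Wadsworth–Emmons olefination copes with the α-quaternary aldehyde and adds C2 and C3 as an (E)-enoate whose geometry is erased in the next step.

Step 9
Reactants: 17 (E)-enoate
Product: 18 methyl 3-[(1S)-dienyl]propanoate
Conditions: Cu(OAc)2 (cat.), 1,2-bis(diphenylphosphino)benzene (cat.), (EtO)2MeSiH, t-BuOH, toluene, rt
Reagents that add atoms: none
Why: Copper hydride 1,4-reduction is a polar hydride transfer that touches only the enoate, leaves the enol ether, the tetrasubstituted and the terminal alkene alone and avoids radical intermediates next to the cyclohexadiene.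

Step 10
Reactants: 18 saturated methyl ester
Product: 19 3-[(1S)-dienyl]propanal (C3 aldehyde)
Conditions: i-Bu2AlH (1.1 equiv), toluene, −78 °C
Reagents that add atoms: none
Why: Partial reduction of the ester with one equivalent of i-Bu2AlH at low temperature stops at the tetrahedral aluminate, which gives the C3 aldehyde on work-up.

Step 11
Reactants: 19 C3 aldehyde; 20 ethyl 2-(triphenylphosphoranylidene)propanoate
Product: 21 ethyl (E)-2-methyl-5-[(1S)-dienyl]pent-2-enoate
Conditions: 20, CH2Cl2, rt
Reagents that add atoms: ethyl 2-(triphenylphosphoranylidene)propanoate, CCOC(=O)C(C)=P(c1ccccc1)(c1ccccc1)c1ccccc1 (compound 20)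
Why: Wittig olefination with the stabilised α-methyl ylide is reliably (E)-selective and brings in C4, C18 and C19 under neutral conditions.

Step 12
Reactants: 21 (E)-enoate
Product: 22 (E)-2-methyl-5-[(1S)-dienyl]pent-2-en-1-ol
Conditions: i-Bu2AlH (2.5 equiv), CH2Cl2, −78 °C
Reagents that add atoms: none
Why: 1,2-Reduction of the enoate with i-Bu2AlH gives the (E)-allylic alcohol needed for directed epoxidation without touching the other alkenes.

Step 13
Reactants: 22 (E)-allylic alcohol
Product: 23 (3R,4R)-epoxy alcohol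
Conditions: Ti(Oi-Pr)4 (cat.), D-(−)-diisopropyl tartrate (cat.), t-BuOOH (decane), 4 Å MS, CH2Cl2, −20 °C
Reagents that add atoms: tert-butyl hydroperoxide, CC(C)(C)OO
Why: Sharpless asymmetric epoxidation oxidises only the alkene bound through its allylic alcohol, and with the D-(−)-tartrate the (E)-2-methylalk-2-en-1-ol gives the (3R,4R)-epoxide (mirror image of the (2S,3S) series obtained with L-(+)-tartrate), which sets C3 and, before inversion, C4 under reagent control.

Step 14
Reactants: 23 (3R,4R)-epoxy alcohol
Product: 24 ring B methyl enol ether with (E)-derived (3R,4R)-epoxide arm and C19 OTBDPS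
Conditions: t-BuPh2SiCl, imidazole, CH2Cl2, 0 °C to rt
Reagents that add atoms: tert-butyl(chloro)diphenylsilane, CC(C)(C)[Si](Cl)(c1ccccc1)c1ccccc1
Why: Standard silylation of the primary alcohol gives a bulky, weakly basic silyl ether that keeps the Lewis acid on the epoxide oxygen and cannot act as a neighbouring group.

Step 15
Reactants: 24 epoxide enol ether
Product: 26 cis-fused (5β-H) 3α-hydroxy-Δ8(9)-6-ketone with C19 OTBDPS, via C6 oxocarbenium aluminate 25 (not isolated)
Conditions: MeAlCl2 (hexanes), CH2Cl2, −78 °C; then 0.5 M aq HCl–THF, 0 °C, brief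
Reagents that add atoms: water, O
Why: MeAlCl2 binds the epoxide oxygen, the C4–O bond lengthens at the tertiary carbon and the enol ether carbon C5 attacks C4 anti to oxygen, giving a C6 oxocarbenium ion that is hydrolysed to the ketone on work-up, which is the known Lewis-acid epoxide-initiated cation–olefin cyclisation with an enol ether as terminator. Ring A closes in a 6-endo mode at the epoxide (C3 and C4 both end up in the ring) and exo with respect to the C5=C6 bond. C4 is set by stereospecific inversion and C3 keeps its oxygen, so both follow from the Sharpless epoxide. C5 is set by the C10 centre: the arm leaves the nearly flat cyclohexadiene on its α face and can only reach the α lobe at C5, so H5 ends β and the fusion is cis at first, which step 16 corrects. With the (E)-derived (3R,4R)-epoxide this α-face attack runs through a chair in which O3 is anti to the new bond, the small C18 methyl lies under ring B and the CH2OSi group points outward, and O3 emerges directly in the 3α configuration of the target. Chemoselectivity rests on the far higher nucleophilicity of the enol ether compared with the tetrasubstituted C8=C9 and terminal alkenes, on the absence of any other Lewis-acid-labile group and on the proton-scavenging Al–Me bond.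

Step 16
Reactants: 26 cis-fused hydroxy ketone
Product: 29 trans-fused (5α-H) 3α-hydroxy-Δ8(9)-6-ketone with C19 OTBDPS, via trans-fused conjugated enone 27 (not isolated), via dipotassium dienolate alkoxide 28 (not isolated)
Conditions: t-BuOK (0.3 equiv), t-BuOH–THF, rt, Ar; then t-BuOK (6 equiv), rt; cannulation into 10% aq AcOH, 0 °C
Reagents that add atoms: none
Why: Catalytic tert-butoxide first equilibrates all enolisable positions, which moves the alkene into conjugation and lets C5 epimerise through the cross-conjugated dienolate to the more stable trans fusion (thermodynamic control of C5), and excess base then forms the extended C6–C9 dienolate whose kinetic α-protonation at C7 on inverse acidic quench restores the C8=C9 alkene (base-mediated deconjugation).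

Step 17
Reactants: 29 trans-fused β,γ-unsaturated ketone
Product: 30 3α,6β-diol
Conditions: i-Bu2AlH (3 equiv), CH2Cl2, −78 °C
Reagents that add atoms: none
Why: Hydride reduction of the hindered ketone with the non-basic, Lewis-acidic i-Bu2AlH is faster than enolisation, and because the axial C19 and C20 groups block the β face the hydride arrives from the α face and sets C6 as the axial 6β-alcohol.

Step 18
Reactants: 30 3α,6β-diol; 31 isovaleric anhydride
Product: 32 3α,6β-bis(isovalerate)
Conditions: isovaleric anhydride (excess), DMAP, Et3N, toluene, 60 °C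
Reagents that add atoms: isovaleric anhydride, CC(C)CC(=O)OC(=O)CC(C)C (compound 31)
Why: DMAP-catalysed acyl transfer (Steglich-type acylation) with excess anhydride and heating is chosen because both hydroxyl groups are axial and hindered, and no other nucleophilic group is present.

Step 19
Reactants: 32 bis(isovalerate) with but-3-enyl chain
Product: 33 C13 methyl ketone
Conditions: PdCl2 (cat.), CuCl, O2 (1 atm), DMF–H2O, rt
Reagents that add atoms: water, O
Why: Tsuji–Wacker oxidation converts only the monosubstituted alkene, with Markovnikov selectivity, into the C13 methyl ketone, whereas the tetrasubstituted C8=C9 bond does not coordinate to palladium.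

Step 20
Reactants: 34 diethylphosphonoacetic acid; 35 2-(trimethylsilyl)ethanol
Product: 36 2-(trimethylsilyl)ethyl diethylphosphonoacetate
Conditions: DCC, DMAP (cat.), CH2Cl2, 0 °C to rt
Reagents that add atoms: 2-(trimethylsilyl)ethanol, C[Si](C)(C)CCO (compound 35)
Why: Steglich esterification gives the phosphonate whose ester can later be removed by fluoride.

Step 21
Reactants: 33 C13 methyl ketone; 36 2-(trimethylsilyl)ethyl diethylphosphonoacetate
Product: 37 (13E)-enoate 2-(trimethylsilyl)ethyl ester
Conditions: 36, NaH, THF, 0 °C; then 33, 45 °C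
Reagents that add atoms: 2-(trimethylsilyl)ethyl diethylphosphonoacetate, CCOP(=O)(CC(=O)OCC[Si](C)(C)C)OCC (compound 36)
Why: Horner–Wadsworth–Emmons olefination of the methyl ketone favours the (E)-enoate (ester anti to the larger C12 chain), the preformed phosphonate anion is too weak a nucleophile to attack the isovalerates, and the minor (Z)-isomer is removed by chromatography.

Step 22
Reactants: 37 fully protected enoate
Product: 38 target CNP0272110.1
Conditions: n-Bu4NF, AcOH (1:1), THF, 0 °C to rt; pH 4 buffer work-up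
Reagents that add atoms: none
Why: Fluoride cleaves the silyl ether and triggers β-elimination of the 2-(trimethylsilyl)ethyl ester (loss of ethene), and the acetic acid buffer protonates the C19 alkoxide at once so that the neighbouring isovalerates do not migrate.

Compound list
1 | 2,3-dimethylbenzoic acid | Cc1cccc(C(=O)O)c1C | starting material
2 | (S)-2-(methoxymethyl)pyrrolidine | COC[C@@H]1CCCN1 | starting material
3 | 2,3-dimethylbenzoyl chloride | Cc1cccc(C(=O)Cl)c1C | intermediate
4 | (2,3-dimethylphenyl)[(2S)-2-(methoxymethyl)pyrrolidin-1-yl]methanone | COC[C@@H]1CCCN1C(=O)c1cccc(C)c1C | intermediate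
5 | 5-(pinacolboryl) derivative of 4 | COC[C@@H]1CCCN1C(=O)c1cc(B2OC(C)(C)C(C)(C)O2)cc(C)c1C | intermediate
6 | (5-hydroxy-2,3-dimethylphenyl)[(2S)-2-(methoxymethyl)pyrrolidin-1-yl]methanone | COC[C@@H]1CCCN1C(=O)c1cc(O)cc(C)c1C | intermediate
7 | iodomethane | CI | starting material
8 | (5-methoxy-2,3-dimethylphenyl)[(2S)-2-(methoxymethyl)pyrrolidin-1-yl]methanone | COC[C@@H]1CCCN1C(=O)c1cc(OC)cc(C)c1C | intermediate
9 | allyl bromide | C=CCBr | starting material
10 | 2-(lithiomethyl) derivative of 8 | COC[C@@H]1CCCN1C(=O)c1cc(OC)cc(C)c1C[Li] | intermediate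
11 | [2-(but-3-en-1-yl)-5-methoxy-3-methylphenyl][(2S)-2-(methoxymethyl)pyrrolidin-1-yl]methanone | COC[C@@H]1CCCN1C(=O)c1cc(OC)cc(C)c1CCC=C | intermediate
12 | potassium amide enolate of the 1,4-dihydro arene | COC[C@@H]1CCCN1C([O-])=C1C=C(OC)CC(C)=C1CCC=C.[K+] | intermediate
13 | [(1S)-2-(but-3-en-1-yl)-5-methoxy-1,3-dimethylcyclohexa-2,5-dien-1-yl][(2S)-2-(methoxymethyl)pyrrolidin-1-yl]methanone (ring C1 = C10) | COC[C@@H]1CCCN1C(=O)[C@@]1(C)C=C(OC)CC(C)=C1CCC=C | intermediate
14 | [(1S)-2-(but-3-en-1-yl)-5-methoxy-1,3-dimethylcyclohexa-2,5-dien-1-yl]methanol | OC[C@@]1(C)C=C(OC)CC(C)=C1CCC=C | intermediate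
15 | (1S)-2-(but-3-en-1-yl)-5-methoxy-1,3-dimethylcyclohexa-2,5-diene-1-carbaldehyde | O=C[C@@]1(C)C=C(OC)CC(C)=C1CCC=C | intermediate
16 | trimethyl phosphonoacetate | COC(=O)CP(=O)(OC)OC | starting material
17 | methyl (2E)-3-[(1S)-2-(but-3-en-1-yl)-5-methoxy-1,3-dimethylcyclohexa-2,5-dien-1-yl]prop-2-enoate | COC(=O)/C=C/[C@@]1(C)C=C(OC)CC(C)=C1CCC=C | intermediate
18 | methyl 3-[(1S)-2-(but-3-en-1-yl)-5-methoxy-1,3-dimethylcyclohexa-2,5-dien-1-yl]propanoate | COC(=O)CC[C@@]1(C)C=C(OC)CC(C)=C1CCC=C | intermediate
19 | 3-[(1S)-2-(but-3-en-1-yl)-5-methoxy-1,3-dimethylcyclohexa-2,5-dien-1-yl]propanal | O=CCC[C@@]1(C)C=C(OC)CC(C)=C1CCC=C | intermediate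
20 | ethyl 2-(triphenylphosphoranylidene)propanoate | CCOC(=O)C(C)=P(c1ccccc1)(c1ccccc1)c1ccccc1 | starting material
21 | ethyl (2E)-2-methyl-5-[(1S)-2-(but-3-en-1-yl)-5-methoxy-1,3-dimethylcyclohexa-2,5-dien-1-yl]pent-2-enoate | CCOC(=O)/C(C)=C/CC[C@@]1(C)C=C(OC)CC(C)=C1CCC=C | intermediate
22 | (2E)-2-methyl-5-[(1S)-2-(but-3-en-1-yl)-5-methoxy-1,3-dimethylcyclohexa-2,5-dien-1-yl]pent-2-en-1-ol | OC/C(C)=C/CC[C@@]1(C)C=C(OC)CC(C)=C1CCC=C | intermediate
23 | {(2R,3R)-2-methyl-3-[2-((1S)-2-(but-3-en-1-yl)-5-methoxy-1,3-dimethylcyclohexa-2,5-dien-1-yl)ethyl]oxiran-2-yl}methanol | COC1=C[C@](C)(CC[C@H]2O[C@]2(C)CO)C(CCC=C)=C(C)C1 | intermediate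
24 | tert-butyldiphenylsilyl ether of 23 (key-step precursor: ring B methyl enol ether, (3R,4R)-epoxide arm on C10, but-3-enyl on C9) | COC1=C[C@](C)(CC[C@H]2O[C@]2(C)CO[Si](c2ccccc2)(c2ccccc2)C(C)(C)C)C(CCC=C)=C(C)C1 | intermediate
25 | cis-fused C6 O-methyl oxocarbenium ion with O3-bound methyldichloroaluminate | CC1=C(CCC=C)[C@@]2(C)CC[C@@H](O[Al-](C)(Cl)Cl)[C@](C)(CO[Si](c3ccccc3)(c3ccccc3)C(C)(C)C)[C@H]2C(=[O+]C)C1 | intermediate
26 | cis-decalin (3R,4S,5S,10S): 3α-hydroxy, 5β-H, 6-ketone, C8=C9, C9 but-3-enyl, C19 OTBDPS (key-step product) | CC1=C(CCC=C)[C@@]2(C)CC[C@@H](O)[C@](C)(CO[Si](c3ccccc3)(c3ccccc3)C(C)(C)C)[C@H]2C(=O)C1 | intermediate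
27 | trans-decalin 3α-hydroxy-7-en-6-one, 5α-H, 9α-H, C19 OTBDPS | CC1=CC(=O)[C@H]2[C@@](C)(CO[Si](c3ccccc3)(c3ccccc3)C(C)(C)C)[C@H](O)CC[C@]2(C)[C@H]1CCC=C | intermediate
28 | dipotassium salt: 3α-alkoxide and C6–C9 extended dienolate, 5α-H | CC1=C(CCC=C)[C@@]2(C)CC[C@@H]([O-])[C@](C)(CO[Si](c3ccccc3)(c3ccccc3)C(C)(C)C)[C@@H]2C([O-])=C1.[K+].[K+] | intermediate
29 | trans-decalin (3R,4S,5R,10S): 3α-hydroxy, 5α-H, 6-ketone, C8=C9, C19 OTBDPS | CC1=C(CCC=C)[C@@]2(C)CC[C@@H](O)[C@](C)(CO[Si](c3ccccc3)(c3ccccc3)C(C)(C)C)[C@@H]2C(=O)C1 | intermediate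
30 | trans-decalin 3α,6β-diol, C8=C9, C19 OTBDPS | CC1=C(CCC=C)[C@@]2(C)CC[C@@H](O)[C@](C)(CO[Si](c3ccccc3)(c3ccccc3)C(C)(C)C)[C@@H]2[C@H](O)C1 | intermediate
31 | isovaleric anhydride | CC(C)CC(=O)OC(=O)CC(C)C | starting material
32 | 3α,6β-bis(isovaleryloxy) derivative of 30 | CC1=C(CCC=C)[C@@]2(C)CC[C@@H](OC(=O)CC(C)C)[C@](C)(CO[Si](c3ccccc3)(c3ccccc3)C(C)(C)C)[C@@H]2[C@H](OC(=O)CC(C)C)C1 | intermediate
33 | C13 methyl ketone (3-oxobutyl chain on C9) | CC1=C(CCC(C)=O)[C@@]2(C)CC[C@@H](OC(=O)CC(C)C)[C@](C)(CO[Si](c3ccccc3)(c3ccccc3)C(C)(C)C)[C@@H]2[C@H](OC(=O)CC(C)C)C1 | intermediate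
34 | diethylphosphonoacetic acid | CCOP(=O)(CC(=O)O)OCC | starting material
35 | 2-(trimethylsilyl)ethanol | C[Si](C)(C)CCO | starting material
36 | 2-(trimethylsilyl)ethyl diethylphosphonoacetate | CCOP(=O)(CC(=O)OCC[Si](C)(C)C)OCC | intermediate
37 | 2-(trimethylsilyl)ethyl (13E)-3α,6β-bis(isovaleryloxy)-19-(tert-butyldiphenylsilyloxy)labda-8,13-dien-15-oate | CC1=C(CC/C(C)=C/C(=O)OCC[Si](C)(C)C)[C@@]2(C)CC[C@@H](OC(=O)CC(C)C)[C@](C)(CO[Si](c3ccccc3)(c3ccccc3)C(C)(C)C)[C@@H]2[C@H](OC(=O)CC(C)C)C1 | intermediate
38 | (3R,4S,5R,6R,10S,13E)-19-hydroxy-3α,6β-bis(isovaleryloxy)labda-8,13-dien-15-oic acid (CNP0272110.1) | CC1=C(CC/C(C)=C/C(=O)O)[C@@]2(C)CC[C@@H](OC(=O)CC(C)C)[C@](C)(CO)[C@@H]2[C@H](OC(=O)CC(C)C)C1 | target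

Total step count: 22. Longest linear sequence: 21 steps (steps 1–19, 21 and 22, from 2,3-dimethylbenzoic acid).

Steps most likely to fail

**Step 15.** The tertiary C4 has to approach the concave α face of ring B. Several processes may therefore outrun C–C bond formation:
- hydride shift within the activated epoxide (Meinwald rearrangement),
- chloride capture,
- attack at C3,
- protonolysis of the methyl enol ether.

Proton loss from the oxocarbenium ion is harmless, because all alkene and C5 isomers converge in step 16.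

The fallback changes the terminator to a silyl dienol ether. It sets out from 24 and comes back at 27.
- The methyl enol ether of 24 is hydrolysed with oxalic acid in wet THF at 0 °C to the monocyclic β,γ-enone F1.
- DBU moves the alkene into conjugation to give the cyclohexenone F2.
- Kinetic deprotonation at C5 (LDA, −78 °C) and O-silylation with t-BuMe2SiCl give the cross-conjugated silyl dienol ether F3.
- MeAlCl2 at −78 °C closes ring A with loss of the silyl group to the cis-fused conjugated enone F4.
- Catalytic t-BuOK epimerises C5 of F4 and the route is rejoined at 27.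

**Step 16.** Three processes would leave cis-fused or conjugated material:
- slow proton exchange at the hindered C5,
- γ-deprotonation at C17 in place of C9,
- γ-protonation during the quench.

The fallback replaces kinetic protonation by a deconjugative reduction of a dienol ester. It sets out from 27 (step 16 stopped and worked up after its first stage) and comes back at 32.
- 27 is heated with isovaleric anhydride and catalytic p-toluenesulfonic acid. This esterifies O3 and traps the thermodynamic extended enol as the dienol ester F5.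
- NaBH4 in aqueous EtOH–THF cleaves the enol ester, and the liberated dienolate is protonated at C7.
- The β,γ-enone is then reduced faster than it reconjugates, giving the 6β-alcohol F6.
- DMAP-catalysed acylation of O6 with isovaleric anhydride gives 32.

**Step 22.** Acyl migration from O3 or O6 to the freed primary C19 hydroxyl may compete, and cleavage of the neopentyl silyl ether under buffered fluoride may be sluggish.

The fallback separates the two unmaskings and avoids any basic medium. It sets out from 33 and comes back at 38.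
- Horner–Wadsworth–Emmons olefination of 33 with commercial allyl diethylphosphonoacetate gives the allyl ester F7.
- HF·pyridine in THF–pyridine removes the silyl group under acidic conditions to give the 19-hydroxy allyl ester F8.
- Pd(PPh3)4 with morpholine (zerovalent palladium, neutral allyl transfer) releases the acid 38.

Further compounds
F1 | step 15 | monocyclic β,γ-enone (C6 ketone, C8=C9) with intact (3R,4R)-epoxide arm | CC1=C(CCC=C)[C@@](C)(CC[C@H]2O[C@]2(C)CO[Si](c2ccccc2)(c2ccccc2)C(C)(C)C)CC(=O)C1
F2 | step 15 | conjugated cyclohex-2-enone (C7=C8, 9-H; either C9 epimer serves) with epoxide arm | CC1=CC(=O)C[C@](C)(CC[C@H]2O[C@]2(C)CO[Si](c2ccccc2)(c2ccccc2)C(C)(C)C)[C@H]1CCC=C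
F3 | step 15 | cross-conjugated 6-(tert-butyldimethylsilyloxy)-5,7-diene with epoxide arm | CC1=CC(O[Si](C)(C)C(C)(C)C)=C[C@](C)(CC[C@H]2O[C@]2(C)CO[Si](c2ccccc2)(c2ccccc2)C(C)(C)C)[C@H]1CCC=C
F4 | step 15 | cis-fused (5β-H) 3α-hydroxy-7-en-6-one, C19 OTBDPS | CC1=CC(=O)[C@@H]2[C@@](C)(CO[Si](c3ccccc3)(c3ccccc3)C(C)(C)C)[C@H](O)CC[C@]2(C)[C@H]1CCC=C
F5 | step 16 | 3α-isovalerate 6-isovaleryloxy-6,8-diene (dienol ester), 5α-H | CC1=C(CCC=C)[C@@]2(C)CC[C@@H](OC(=O)CC(C)C)[C@](C)(CO[Si](c3ccccc3)(c3ccccc3)C(C)(C)C)[C@@H]2C(OC(=O)CC(C)C)=C1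
F6 | step 16 | 3α-isovalerate 6β-alcohol, C8=C9 | CC1=C(CCC=C)[C@@]2(C)CC[C@@H](OC(=O)CC(C)C)[C@](C)(CO[Si](c3ccccc3)(c3ccccc3)C(C)(C)C)[C@@H]2[C@H](O)C1
F7 | step 22 | allyl (13E)-enoate, C19 OTBDPS | CC1=C(CC/C(C)=C/C(=O)OCC=C)[C@@]2(C)CC[C@@H](OC(=O)CC(C)C)[C@](C)(CO[Si](c3ccccc3)(c3ccccc3)C(C)(C)C)[C@@H]2[C@H](OC(=O)CC(C)C)C1
F8 | step 22 | allyl (13E)-enoate, free C19 hydroxyl | CC1=C(CC/C(C)=C/C(=O)OCC=C)[C@@]2(C)CC[C@@H](OC(=O)CC(C)C)[C@](C)(CO)[C@@H]2[C@H](OC(=O)CC(C)C)C1
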